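Target 9 consists of two identical benzene rings (A and B). Each carries OH at C1 and C3 and is joined at C5, the ring carbon meta to both oxygens, to an unbranched, unfunctionalised (CH2)14 chain. The twofold symmetry makes the two C5–CH2 bonds equivalent, and both chain ends are plain primary carbons that can be reached as radicals.
Key disconnection: both C5–CH2 bonds are cut at once, giving two molecules of 1-iodo-3,5-dimethoxybenzene and a tetradecane-1,14-diyl unit. That unit is hexadecanedioic acid minus two CO2, used as its bis(N-hydroxyphthalimide) ester. All three partners are electrophiles and are joined reductively at nickel.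
Around the key step there is only activation of the diacid before it and fourfold O-demethylation after it.
No ring is formed in the route: rings A and B are bought with the 1,3,5-pattern already in place.

Key step: step 2

Remark: 9 has no stereocentre and no double-bond geometry, so no step has to control configuration and all SMILES are written without stereo descriptors.

Step 1
Reactants: 1 hexadecanedioic acid; 2 N-hydroxyphthalimide (2.2 equiv)
Product: 4 bis(1,3-dioxoisoindolin-2-yl) hexadecanedioate, via monoester 3 (not isolated)
Conditions: N,N'-diisopropylcarbodiimide (DIC, 2.3 equiv), DMAP (0.2 equiv), CH2Cl2/THF, 0 °C to rt; recrystallisation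
Reagents that add atoms: none
Why: This is a Steglich-type carbodiimide esterification in which DIC activates each carboxyl group and DMAP relays the acyl group to the N–OH oxygen of 2; the two ends lie fourteen methylenes apart and react independently, and no stereocentre is involved.

Step 2
Reactants: 4 bis(1,3-dioxoisoindolin-2-yl) hexadecanedioate; 5 1-iodo-3,5-dimethoxybenzene (2.6 equiv)
Product: 7 1,14-bis(3,5-dimethoxyphenyl)tetradecane, via monoaryl ester 6 (not isolated)
Conditions: NiBr2(dme) (20 mol %), 4,4'-di-tert-butyl-2,2'-bipyridine (dtbbpy, 20 mol %), Zn powder (5 equiv), N,N-dimethylacetamide, rt, argon, slow addition of 4; aqueous HCl work-up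
Reagents that add atoms: none
Why: Zn reduces NiBr2(dme)/dtbbpy to zerovalent nickel, which inserts into the carbon–iodine bond of 5 to give an aryl complex of divalent nickel, while single-electron transfer from low-valent nickel or Zn to one phthalimide ester end of 4 breaks the N–O bond and expels CO2, which leaves a primary alkyl radical at what becomes the benzylic CH2. Capture of this radical by the aryl nickel complex gives trivalent nickel, reductive elimination forms the ring carbon–CH2 bond and gives 6, and the same cycle at the remaining ester end of 6 forms the second, equivalent bond, so that three components, two C–C bonds and the whole C26 skeleton come together in one operation. The closest known reaction type is the nickel-catalysed decarboxylative cross-electrophile coupling of primary alkyl N-hydroxyphthalimide esters with aryl iodides, a union of two electrophilic carbons that is used here at both ends of one substrate. No ring is closed and no stereocentre is formed. The step needs cross-selectivity over biaryl formation, alkyl–alkyl dimerisation and hydrogen abstraction by the radical; it is secured by the different activation modes of the partners (two-electron oxidative addition for the sp2 carbon–iodine bond, one-electron reduction for the ester), by an excess of 5 and by slow addition of 4, which keeps the radical concentration low. The site on the ring is fixed by the iodine at the carbon meta to both methoxy groups, whose oxygen lone pairs do not enrich that carbon and so do not slow the oxidative addition, the fourteen-carbon spacer keeps the two ends independent, and the methyl ethers are inert to Zn and low-valent nickel at room temperature.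

Step 3
Reactants: 7 1,14-bis(3,5-dimethoxyphenyl)tetradecane
Product: 9 bisnorstriatol, via boron aryloxide 8 (not isolated)
Conditions: BBr3 (6 equiv), CH2Cl2, −78 °C to rt; then H2O, 0 °C
Reagents that add atoms: boron tribromide, BrB(Br)Br (its boron and bromine stand only in intermediate 8; none of them remains in 9)
Why: This is a Lewis-acid cleavage of aryl methyl ethers, in which BBr3 binds each ether oxygen, bromide removes the methyl group by SN2 attack, and water frees the four phenols from 8, while the saturated chain and the arenes are inert.

Compound list
1 | hexadecanedioic acid | OC(=O)CCCCCCCCCCCCCCC(=O)O | starting material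
2 | N-hydroxyphthalimide | O=C1c2ccccc2C(=O)N1O | starting material
3 | 16-[(1,3-dioxoisoindolin-2-yl)oxy]-16-oxohexadecanoic acid | OC(=O)CCCCCCCCCCCCCCC(=O)ON1C(=O)c2ccccc2C1=O | intermediate
4 | bis(1,3-dioxoisoindolin-2-yl) hexadecanedioate | O=C1c2ccccc2C(=O)N1OC(=O)CCCCCCCCCCCCCCC(=O)ON1C(=O)c2ccccc2C1=O | intermediate
5 | 1-iodo-3,5-dimethoxybenzene | COc1cc(I)cc(OC)c1 | starting material
6 | 1,3-dioxoisoindolin-2-yl 15-(3,5-dimethoxyphenyl)pentadecanoate | COc1cc(CCCCCCCCCCCCCCC(=O)ON2C(=O)c3ccccc3C2=O)cc(OC)c1 | intermediate
7 | 1,14-bis(3,5-dimethoxyphenyl)tetradecane | COc1cc(CCCCCCCCCCCCCCc2cc(OC)cc(OC)c2)cc(OC)c1 | intermediate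
8 | 1,14-bis[3,5-bis(dibromoboryloxy)phenyl]tetradecane | BrB(Br)Oc1cc(CCCCCCCCCCCCCCc2cc(OB(Br)Br)cc(OB(Br)Br)c2)cc(OB(Br)Br)c1 | intermediate
9 | bisnorstriatol, 5,5'-(tetradecane-1,14-diyl)bis(benzene-1,3-diol) | Oc1cc(O)cc(CCCCCCCCCCCCCCc2cc(O)cc(O)c2)c1 | target

Total step count: 3
Longest linear sequence: 3 steps

Steps most likely to fail

Step 2. Cross-selectivity may be lost at one of the two chain ends. The primary radical may abstract hydrogen from the solvent, two alkyl radicals may dimerise to chain-doubled material, or the aryl iodide may homocouple. Any of these would leave mixtures of similar polarity that are hard to separate. The fallback gives up the radical and uses a chain terminus of conventional nucleophilic polarity. It sets out from 5 and comes back to the route at 7. Commercial tetradeca-1,13-diene F1 is hydroborated at both terminal alkenes with 9-BBN-H (THF, 0 °C to rt). This should give 1,14-bis(9-borabicyclo[3.3.1]nonan-9-yl)tetradecane F2. That compound is used in solution and coupled twice with 5 (2.2 equiv) under PdCl2(dppf), aqueous K3PO4, THF/DMF, 60 °C. This is a double B-alkyl Suzuki–Miyaura coupling.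

Step 3. Cleavage of the four ethers may stop short and leave partly methylated phenols. The electron-rich resorcinol rings may also darken by air oxidation during the acidic aqueous work-up. The fallback changes the protecting group so that the last step is a neutral hydrogenolysis. It sets out from 4 and comes back to the route at 9. Commercial 5-iodoresorcinol F3 is O-benzylated (benzyl bromide, K2CO3, DMF, rt) to 1,3-bis(benzyloxy)-5-iodobenzene F4. This iodide takes the place of 5 in the coupling with 4 under the conditions of step 2. The coupling should give 1,14-bis[3,5-bis(benzyloxy)phenyl]tetradecane F5. Hydrogenolysis (H2, Pd/C, EtOAc/EtOH, rt) then frees the four phenols.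

Step 1. The second esterification may stay incomplete because the diacid dissolves poorly. The activated acid may also rearrange by O-to-N acyl shift, and the active ester may hydrolyse during purification. The fallback avoids the active ester altogether but keeps the logic of a C16 diacid that loses two carbons. It sets out from 1 and comes back to the route at 7. Both carboxyl groups of 1 are replaced by iodine in a Hunsdiecker-type decarboxylative iodination (PhI(OAc)2, I2, 1,2-dichloroethane, visible light, reflux). This should give 1,14-diiodotetradecane F6. It is then joined to 5 (2.6 equiv) by nickel-catalysed cross-electrophile coupling of an alkyl iodide with an aryl iodide. The conditions are NiI2·xH2O, dtbbpy, 1,2-bis(diphenylphosphino)benzene, pyridine, Mn powder, DMPU, 60 °C.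

Further compounds
F1 | step 2 | tetradeca-1,13-diene | C=CCCCCCCCCCCCC=C
F2 | step 2 | 1,14-bis(9-borabicyclo[3.3.1]nonan-9-yl)tetradecane | C1CC2CCCC(C1)B2CCCCCCCCCCCCCCB1C2CCCC1CCC2
F3 | step 3 | 5-iodoresorcinol | Oc1cc(I)cc(O)c1
F4 | step 3 | 1,3-bis(benzyloxy)-5-iodobenzene | Ic1cc(OCc2ccccc2)cc(OCc2ccccc2)c1
F5 | step 3 | 1,14-bis[3,5-bis(benzyloxy)phenyl]tetradecane | C(c1ccccc1)Oc1cc(CCCCCCCCCCCCCCc2cc(OCc3ccccc3)cc(OCc3ccccc3)c2)cc(OCc2ccccc2)c1
F6 | step 1 | 1,14-diiodotetradecane | ICCCCCCCCCCCCCCI
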